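**Retrosynthetic overview**
- The C8 2-(hydroxymethyl)acrylate is attached last. The 13-acetoxy-Δ7(11)-butenolide comes from ring-closing metathesis of a C6 2-(acetoxymethyl)acrylate onto a C7 exo-methylene.
- The ten-membered carbocycle is closed at C6–C7 by a Ni/Cr-catalysed coupling of a 2-iodoallyl silyl ether with an α,β-epoxy aldehyde, which also sets C6.
- The C4/C5 epoxide comes from Sharpless epoxidation of a (Z)-allylic alcohol. The open-chain ketone comes from a Weinreb amide (C7–C10, C1) and a Grignard reagent (C2–C6).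
- The Weinreb amide comes from methyl (S)-3-bromo-2-methylpropanoate (C10), acryloyl chloride and a CBS reduction (C8). The Grignard reagent comes from but-2-yn-1-ol and oxirane.
- Ring order: epoxide on the open chain, then the ten-membered ring, then the butenolide.

Assumption: germacrane numbering is used for atom labels (target = 4R,5S,6S,8S,10R; C1 ketone, C12 lactone carbonyl, C13 acetoxymethyl), compounds 1, 2, 9, 12, 23 and 29 are taken as commercial, and the acetal carbon of the 1-ethoxyethyl group in 11 and 13–18 is a mixture of both configurations.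

**Route**

Step 1
Reactants: 1 methyl (S)-3-bromo-2-methylpropanoate; 2 acryloyl chloride
Product: 4 methyl (R)-2-methyl-4-oxohex-5-enoate, via alkylzinc bromide 3 (not isolated)
Conditions: Zn dust, LiCl, THF, 40 °C; then 2, Pd(PPh3)4 (3 mol %), THF, 0 °C to rt
Reagents that add atoms: none
Why: LiCl-promoted zinc insertion gives a β-zincio ester whose stereocentre is not at the metal-bearing carbon, and Pd-catalysed Negishi acylation with the acid chloride gives the γ-keto ester with C10 carried over unchanged from 1.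

Step 2
Reactants: 4 methyl (R)-2-methyl-4-oxohex-5-enoate
Product: 5 methyl (R)-5-iodo-2-methyl-4-oxohex-5-enoate
Conditions: I2, pyridine/CH2Cl2 (1:1), 0 °C to rt
Reagents that add atoms: iodine, II
Why: Johnson α-iodination, in which pyridine adds to the enone, the enolate is iodinated and pyridine is lost again (addition–elimination), gives the 2-iodo-1-en-3-one without touching C10.

Step 3
Reactants: 5 methyl (R)-5-iodo-2-methyl-4-oxohex-5-enoate
Product: 6 methyl (2R,4S)-4-hydroxy-5-iodo-2-methylhex-5-enoate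
Conditions: (R)-Me-CBS (20 mol %), catecholborane, toluene, −78 °C; MeOH, aq NaHCO3; used at once
Reagents that add atoms: none
Why: Corey–Bakshi–Shibata reduction in which the α-iodovinyl group acts as the large substituent, so the (R)-catalyst delivers hydride to give the (S)-carbinol (C8) under catalyst control.

Step 4
Reactants: 6 methyl (2R,4S)-4-hydroxy-5-iodo-2-methylhex-5-enoate
Product: 7 methyl (2R,4S)-4-[(tert-butyldimethylsilyl)oxy]-5-iodo-2-methylhex-5-enoate
Conditions: TBSOTf, 2,6-lutidine, CH2Cl2, −78 to 0 °C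
Reagents that add atoms: tert-butyldimethylsilyl triflate, CC(C)(C)[Si](C)(C)OS(=O)(=O)C(F)(F)F
Why: Silylation of the secondary alcohol with the silyl triflate is faster than lactonisation onto the methyl ester and leaves both stereocentres untouched.

Step 5
Reactants: 7 methyl (2R,4S)-4-[(tert-butyldimethylsilyl)oxy]-5-iodo-2-methylhex-5-enoate
Product: 8 (2R,4S)-4-[(tert-butyldimethylsilyl)oxy]-5-iodo-N-methoxy-N,2-dimethylhex-5-enamide
Conditions: MeNHOMe·HCl, iPrMgCl, THF, −20 to −10 °C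
Reagents that add atoms: N,O-dimethylhydroxylamine hydrochloride, CNOC.Cl
Why: Direct ester-to-Weinreb-amide exchange with the chloromagnesium amide at low temperature leaves the α-stereocentre and the alkenyl iodide intact.

Step 6
Reactants: 9 but-2-yn-1-ol
Product: 10 (Z)-3-iodobut-2-en-1-ol
Conditions: Red-Al, THF, 0 °C to rt; then I2, THF, −78 °C to rt
Reagents that add atoms: iodine, II
Why: Hydroxyl-directed trans-hydroalumination puts aluminium on C3, and iodinolysis with retention gives the (Z)-iodoalkene that fixes the later C4=C5 geometry.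

Step 7
Reactants: 10 (Z)-3-iodobut-2-en-1-ol
Product: 11 (Z)-1-(1-ethoxyethoxy)-3-iodobut-2-ene
Conditions: ethyl vinyl ether, PPTS (cat.), CH2Cl2, 0 °C to rt
Reagents that add atoms: ethyl vinyl ether, C=COCC
Why: Acid-catalysed acetalisation masks the alcohol as a base-stable acetal that dilute acid removes later.

Step 8
Reactants: 11 (Z)-1-(1-ethoxyethoxy)-3-iodobut-2-ene; 12 oxirane
Product: 14 (Z)-5-(1-ethoxyethoxy)-3-methylpent-3-en-1-ol, via alkenyllithium 13 (not isolated)
Conditions: t-BuLi (2.1 equiv), Et2O, −78 °C; then 12, −78 to −20 °C; H2O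
Reagents that add atoms: none
Why: Iodine–lithium exchange proceeds with retention of alkene geometry, and SN2 opening of oxirane by the alkenyllithium gives the (Z)-homoallylic alcohol.

Step 9
Reactants: 14 (Z)-5-(1-ethoxyethoxy)-3-methylpent-3-en-1-ol
Product: 16 (Z)-5-bromo-1-(1-ethoxyethoxy)-3-methylpent-2-ene, via mesylate 15 (not isolated)
Conditions: MsCl, Et3N, THF, 0 °C; then LiBr, THF, rt to 40 °C
Reagents that add atoms: lithium bromide, [Li+].[Br-]
Why: Mesylation followed by Finkelstein-type bromide displacement runs under non-acidic conditions that spare the acetal and the (Z)-alkene.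

Step 10
Reactants: 16 (Z)-5-bromo-1-(1-ethoxyethoxy)-3-methylpent-2-ene; 8 (2R,4S)-4-[(tert-butyldimethylsilyl)oxy]-5-iodo-N-methoxy-N,2-dimethylhex-5-enamide
Product: 19 (2Z,7R,9S)-9-[(tert-butyldimethylsilyl)oxy]-1-hydroxy-10-iodo-3,7-dimethylundeca-2,10-dien-6-one, via Grignard reagent 17 (not isolated), via ethoxyethyl ketone 18 (not isolated)
Conditions: 16, Mg, THF, rt to 40 °C; then 8, THF, 0 °C; then 1 M aq HCl, THF, rt, 45 min
Reagents that add atoms: none
Why: Weinreb ketone synthesis stops at the chelated tetrahedral intermediate, so the ketone appears only on quench with C10 intact, and the dilute acid of the work-up also cleaves the ethoxyethyl acetal while the secondary TBS ether survives.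

Step 11
Reactants: 19 (2Z,7R,9S)-9-[(tert-butyldimethylsilyl)oxy]-1-hydroxy-10-iodo-3,7-dimethylundeca-2,10-dien-6-one
Product: 20 (4R,6S)-6-[(tert-butyldimethylsilyl)oxy]-1-[(2R,3S)-3-(hydroxymethyl)-2-methyloxiran-2-yl]-7-iodo-4-methyloct-7-en-3-one
Conditions: Ti(OiPr)4, L-(+)-diethyl tartrate, TBHP, 4 Å MS, CH2Cl2, −20 °C
Reagents that add atoms: tert-butyl hydroperoxide, CC(C)(C)OO
Why: Sharpless asymmetric epoxidation with L-(+)-tartrate epoxidises the (Z)-allylic alcohol on the face that gives the (4R,5S) epoxide under reagent control, as for nerol, while the ketone and the alkenyl iodide are inert.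

Step 12
Reactants: 20 (4R,6S)-6-[(tert-butyldimethylsilyl)oxy]-1-[(2R,3S)-3-(hydroxymethyl)-2-methyloxiran-2-yl]-7-iodo-4-methyloct-7-en-3-one
Product: 21 (2R,3R)-3-{(4R,6S)-6-[(tert-butyldimethylsilyl)oxy]-7-iodo-4-methyl-3-oxooct-7-en-1-yl}-3-methyloxirane-2-carbaldehyde
Conditions: Dess–Martin periodinane, NaHCO3, CH2Cl2, 0 °C to rt; used at once
Reagents that add atoms: none
Why: Buffered Dess–Martin oxidation gives the sensitive α,β-epoxy aldehyde without epimerisation at C5 or C10.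

Step 13
Reactants: 21 (2R,3R)-3-{(4R,6S)-6-[(tert-butyldimethylsilyl)oxy]-7-iodo-4-methyl-3-oxooct-7-en-1-yl}-3-methyloxirane-2-carbaldehyde
Product: 22 (1R,5R,7S,9S,10S)-7-[(tert-butyldimethylsilyl)oxy]-9-hydroxy-1,5-dimethyl-8-methylidene-11-oxabicyclo[8.1.0]undecan-4-one
Conditions: CrCl2 (20 mol %), Kishi-type oxazoline–sulfonamide ligand (22 mol %), proton sponge (22 mol %), NiCl2·2,9-dimethylphenanthroline (5 mol %), Mn, Cp2ZrCl2, LiCl, MeCN, rt, syringe-pump addition to 2 mM
Reagents that add atoms: none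
Why: Proposed new method: a Cr-catalytic, ligand-controlled Ni/Cr (Nozaki–Hiyama–Kishi) ring closure onto an α,β-epoxy aldehyde to a ten-membered carbocycle, in which Ni(0) inserts into the C7–I bond, the alkenyl group passes to the chiral Cr(III)–sulfonamide complex and adds to the C6 aldehyde through an open transition state with the epoxide C5–O bond anti to the forming C6–C7 bond (Felkin–Anh), the ligand antipode being picked by a matched/mismatched screen so that catalyst and substrate both favour (6S), while Cp2ZrCl2 frees the chromium alkoxide, Mn returns Cr(III) to Cr(II) and the cis-epoxide acts as a turn element; the closest known reactions are catalytic asymmetric Ni/Cr couplings and macrocyclisations of 2-iodoalkenes with aldehydes and stoichiometric NHK closures of nine- to eleven-membered carbocycles.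

Step 14
Reactants: 23 2-(hydroxymethyl)prop-2-enoic acid
Product: 24 2-(acetoxymethyl)prop-2-enoic acid
Conditions: Ac2O, pyridine, CH2Cl2, 0 °C to rt; then H2O, dilute HCl work-up
Reagents that add atoms: acetic anhydride, CC(=O)OC(C)=O
Why: Acetylation of the primary allylic alcohol, with the aqueous work-up hydrolysing any mixed anhydride back to the free acid.

Step 15
Reactants: 24 2-(acetoxymethyl)prop-2-enoic acid
Product: 25 2-(acetoxymethyl)prop-2-enoyl chloride
Conditions: (COCl)2, DMF (cat.), CH2Cl2, 0 °C to rt; concentrated and used crude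
Reagents that add atoms: oxalyl chloride, O=C(Cl)C(=O)Cl
Why: Vilsmeier-type activation converts the acid into the acid chloride needed to acylate a hindered alcohol without nucleophilic amine catalysts that could attack the allylic acetate.

Step 16
Reactants: 22 (1R,5R,7S,9S,10S)-7-[(tert-butyldimethylsilyl)oxy]-9-hydroxy-1,5-dimethyl-8-methylidene-11-oxabicyclo[8.1.0]undecan-4-one; 25 2-(acetoxymethyl)prop-2-enoyl chloride
Product: 26 (1S,2S,4S,6R,10R)-4-[(tert-butyldimethylsilyl)oxy]-6,10-dimethyl-3-methylidene-7-oxo-11-oxabicyclo[8.1.0]undecan-2-yl 2-(acetoxymethyl)prop-2-enoate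
Conditions: pyridine, CH2Cl2, −20 to 0 °C
Reagents that add atoms: none
Why: O-Acylation of the C6 alcohol by the acid chloride through an acylpyridinium ion forms the ester without touching the C6 configuration.

Step 17
Reactants: 26 (1S,2S,4S,6R,10R)-4-[(tert-butyldimethylsilyl)oxy]-6,10-dimethyl-3-methylidene-7-oxo-11-oxabicyclo[8.1.0]undecan-2-yl 2-(acetoxymethyl)prop-2-enoate
Product: 27 (4R,5S,6S,8S,10R)-13-acetoxy-8-[(tert-butyldimethylsilyl)oxy]-4,5-epoxy-1-oxogermacr-7(11)-en-6,12-olide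
Conditions: Hoveyda–Grubbs II (15 mol % in portions), 1,4-benzoquinone (20 mol %), toluene (5 mM), 80 °C, argon sparge
Reagents that add atoms: none
Why: Ring-closing metathesis of the two 1,1-disubstituted alkenes forms the tetrasubstituted C7=C11 bond of the five-membered lactone, driven by loss of ethylene and by the five-ring closure.

Step 18
Reactants: 27 (4R,5S,6S,8S,10R)-13-acetoxy-8-[(tert-butyldimethylsilyl)oxy]-4,5-epoxy-1-oxogermacr-7(11)-en-6,12-olide
Product: 28 (4R,5S,6S,8S,10R)-13-acetoxy-4,5-epoxy-8-hydroxy-1-oxogermacr-7(11)-en-6,12-olide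
Conditions: HF·pyridine, pyridine, THF, 0 °C to rt
Reagents that add atoms: none
Why: Buffered HF·pyridine desilylation removes the secondary TBS ether under conditions that spare trisubstituted epoxides, acetates and the base-sensitive butenolide.

Step 19
Reactants: 29 methyl 2-(hydroxymethyl)prop-2-enoate
Product: 30 methyl 2-{[(tert-butyldimethylsilyl)oxy]methyl}prop-2-enoate
Conditions: TBSCl, imidazole, DMF, 0 °C to rt
Reagents that add atoms: tert-butyldimethylsilyl chloride, CC(C)(C)[Si](C)(C)Cl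
Why: Standard imidazole-promoted silylation of the primary alcohol.

Step 20
Reactants: 30 methyl 2-{[(tert-butyldimethylsilyl)oxy]methyl}prop-2-enoate
Product: 31 2-{[(tert-butyldimethylsilyl)oxy]methyl}prop-2-enoic acid
Conditions: LiOH, THF/H2O, 0 °C to rt; then 1 M HCl to pH 4 at 0 °C
Reagents that add atoms: lithium hydroxide, [Li+].[OH-]
Why: Saponification of the methyl ester, with the primary TBS ether surviving the cold, brief acidification.

Step 21
Reactants: 28 (4R,5S,6S,8S,10R)-13-acetoxy-4,5-epoxy-8-hydroxy-1-oxogermacr-7(11)-en-6,12-olide; 31 2-{[(tert-butyldimethylsilyl)oxy]methyl}prop-2-enoic acid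
Product: 32 (4R,5S,6S,8S,10R)-13-acetoxy-8-[(2-{[(tert-butyldimethylsilyl)oxy]methyl}prop-2-enoyl)oxy]-4,5-epoxy-1-oxogermacr-7(11)-en-6,12-olide
Conditions: DIC, DMAP (cat.), CH2Cl2, 0 °C to rt
Reagents that add atoms: none
Why: Steglich esterification traps the open hydroxy-ketone form of 28 (any transannular C1/C8 hemiketal is in equilibrium with it) without touching a stereocentre.

Step 22
Reactants: 32 (4R,5S,6S,8S,10R)-13-acetoxy-8-[(2-{[(tert-butyldimethylsilyl)oxy]methyl}prop-2-enoyl)oxy]-4,5-epoxy-1-oxogermacr-7(11)-en-6,12-olide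
Product: 33 (4R,5S,6S,8S,10R)-13-acetoxy-4,5-epoxy-8-{[2-(hydroxymethyl)prop-2-enoyl]oxy}-1-oxogermacr-7(11)-en-6,12-olide (CNP0258719.1)
Conditions: HF·pyridine, pyridine, THF, 0 °C
Reagents that add atoms: none
Why: Mild fluoride-acid cleavage of the primary TBS ether leaves the acetate, both esters and the epoxide in place and gives the target.

**Compound list**
1 | methyl (S)-3-bromo-2-methylpropanoate | COC(=O)[C@H](C)CBr | starting material
2 | acryloyl chloride | C=CC(=O)Cl | starting material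
3 | [(2S)-3-methoxy-2-methyl-3-oxopropyl]zinc bromide | COC(=O)[C@H](C)C[Zn]Br | intermediate
4 | methyl (R)-2-methyl-4-oxohex-5-enoate | COC(=O)[C@H](C)CC(=O)C=C | intermediate
5 | methyl (R)-5-iodo-2-methyl-4-oxohex-5-enoate | COC(=O)[C@H](C)CC(=O)C(I)=C | intermediate
6 | methyl (2R,4S)-4-hydroxy-5-iodo-2-methylhex-5-enoate | COC(=O)[C@H](C)C[C@H](O)C(I)=C | intermediate
7 | methyl (2R,4S)-4-[(tert-butyldimethylsilyl)oxy]-5-iodo-2-methylhex-5-enoate | COC(=O)[C@H](C)C[C@H](O[Si](C)(C)C(C)(C)C)C(I)=C | intermediate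
8 | (2R,4S)-4-[(tert-butyldimethylsilyl)oxy]-5-iodo-N-methoxy-N,2-dimethylhex-5-enamide | CON(C)C(=O)[C@H](C)C[C@H](O[Si](C)(C)C(C)(C)C)C(I)=C | intermediate
9 | but-2-yn-1-ol | CC#CCO | starting material
10 | (Z)-3-iodobut-2-en-1-ol | OC/C=C(/C)I | intermediate
11 | (Z)-1-(1-ethoxyethoxy)-3-iodobut-2-ene | CCOC(C)OC/C=C(/C)I | intermediate
12 | oxirane | C1CO1 | starting material
13 | (E)-[4-(1-ethoxyethoxy)but-2-en-2-yl]lithium (Li cis to the CH2O group) | CCOC(C)OC/C=C(/C)[Li] | intermediate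
14 | (Z)-5-(1-ethoxyethoxy)-3-methylpent-3-en-1-ol | CCOC(C)OC/C=C(/C)CCO | intermediate
15 | (Z)-5-(1-ethoxyethoxy)-3-methylpent-3-en-1-yl methanesulfonate | CCOC(C)OC/C=C(/C)CCOS(C)(=O)=O | intermediate
16 | (Z)-5-bromo-1-(1-ethoxyethoxy)-3-methylpent-2-ene | CCOC(C)OC/C=C(/C)CCBr | intermediate
17 | [(3Z)-5-(1-ethoxyethoxy)-3-methylpent-3-en-1-yl]magnesium bromide | CCOC(C)OC/C=C(/C)CC[Mg]Br | intermediate
18 | (2Z,7R,9S)-9-[(tert-butyldimethylsilyl)oxy]-1-(1-ethoxyethoxy)-10-iodo-3,7-dimethylundeca-2,10-dien-6-one | CCOC(C)OC/C=C(/C)CCC(=O)[C@H](C)C[C@H](O[Si](C)(C)C(C)(C)C)C(I)=C | intermediate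
19 | (2Z,7R,9S)-9-[(tert-butyldimethylsilyl)oxy]-1-hydroxy-10-iodo-3,7-dimethylundeca-2,10-dien-6-one | OC/C=C(/C)CCC(=O)[C@H](C)C[C@H](O[Si](C)(C)C(C)(C)C)C(I)=C | intermediate
20 | (4R,6S)-6-[(tert-butyldimethylsilyl)oxy]-1-[(2R,3S)-3-(hydroxymethyl)-2-methyloxiran-2-yl]-7-iodo-4-methyloct-7-en-3-one | OC[C@@H]1O[C@]1(C)CCC(=O)[C@H](C)C[C@H](O[Si](C)(C)C(C)(C)C)C(I)=C | intermediate
21 | (2R,3R)-3-{(4R,6S)-6-[(tert-butyldimethylsilyl)oxy]-7-iodo-4-methyl-3-oxooct-7-en-1-yl}-3-methyloxirane-2-carbaldehyde | O=C[C@@H]1O[C@]1(C)CCC(=O)[C@H](C)C[C@H](O[Si](C)(C)C(C)(C)C)C(I)=C | intermediate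
22 | (1R,5R,7S,9S,10S)-7-[(tert-butyldimethylsilyl)oxy]-9-hydroxy-1,5-dimethyl-8-methylidene-11-oxabicyclo[8.1.0]undecan-4-one | CC(C)(C)[Si](C)(C)O[C@H]1C[C@@H](C)C(=O)CC[C@@]2(C)O[C@H]2[C@@H](O)C1=C | intermediate
23 | 2-(hydroxymethyl)prop-2-enoic acid | C=C(CO)C(=O)O | starting material
24 | 2-(acetoxymethyl)prop-2-enoic acid | CC(=O)OCC(=C)C(=O)O | intermediate
25 | 2-(acetoxymethyl)prop-2-enoyl chloride | CC(=O)OCC(=C)C(=O)Cl | intermediate
26 | (1S,2S,4S,6R,10R)-4-[(tert-butyldimethylsilyl)oxy]-6,10-dimethyl-3-methylidene-7-oxo-11-oxabicyclo[8.1.0]undecan-2-yl 2-(acetoxymethyl)prop-2-enoate | CC(C)(C)[Si](C)(C)O[C@H]1C[C@@H](C)C(=O)CC[C@@]2(C)O[C@H]2[C@@H](OC(=O)C(=C)COC(C)=O)C1=C | intermediate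
27 | (4R,5S,6S,8S,10R)-13-acetoxy-8-[(tert-butyldimethylsilyl)oxy]-4,5-epoxy-1-oxogermacr-7(11)-en-6,12-olide | CC(C)(C)[Si](C)(C)O[C@H]1C[C@@H](C)C(=O)CC[C@@]2(C)O[C@H]2[C@H]2OC(=O)C(COC(C)=O)=C12 | intermediate
28 | (4R,5S,6S,8S,10R)-13-acetoxy-4,5-epoxy-8-hydroxy-1-oxogermacr-7(11)-en-6,12-olide | O[C@H]1C[C@@H](C)C(=O)CC[C@@]2(C)O[C@H]2[C@H]2OC(=O)C(COC(C)=O)=C12 | intermediate
29 | methyl 2-(hydroxymethyl)prop-2-enoate | C=C(CO)C(=O)OC | starting material
30 | methyl 2-{[(tert-butyldimethylsilyl)oxy]methyl}prop-2-enoate | C=C(CO[Si](C)(C)C(C)(C)C)C(=O)OC | intermediate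
31 | 2-{[(tert-butyldimethylsilyl)oxy]methyl}prop-2-enoic acid | C=C(CO[Si](C)(C)C(C)(C)C)C(=O)O | intermediate
32 | (4R,5S,6S,8S,10R)-13-acetoxy-8-[(2-{[(tert-butyldimethylsilyl)oxy]methyl}prop-2-enoyl)oxy]-4,5-epoxy-1-oxogermacr-7(11)-en-6,12-olide | C=C(CO[Si](C)(C)C(C)(C)C)C(=O)O[C@H]1C[C@@H](C)C(=O)CC[C@@]2(C)O[C@H]2[C@H]2OC(=O)C(COC(C)=O)=C12 | intermediate
33 | (4R,5S,6S,8S,10R)-13-acetoxy-4,5-epoxy-8-{[2-(hydroxymethyl)prop-2-enoyl]oxy}-1-oxogermacr-7(11)-en-6,12-olide (CNP0258719.1) | C=C(CO)C(=O)O[C@H]1C[C@@H](C)C(=O)CC[C@@]2(C)O[C@H]2[C@H]2OC(=O)C(COC(C)=O)=C12 | target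

**Step count**
Total: 22 steps. Longest linear sequence: 14 steps (1–5, 10–13, 16–18, 21, 22). The branches are steps 6–9, 14–15 and 19–20.

**Three steps most likely to fail**

Step 13 (the proposed new ring closure). The risks are oligomerisation, attack of the Lewis-acidic metal salts on the epoxy aldehyde, and a ring-strain preference for the wrong C6 epimer. The fallback sets out from 21 and comes back at 26. Compound 21 is cyclised under the classical ligand-free conditions (CrCl2 6 equiv, NiCl2 1 mol %, DMSO/THF, 2 mM), which are established for nine- to eleven-membered carbocycles and rely on substrate (Felkin) control alone. The desired alcohol 22 goes on through step 16. The C9-epimeric alcohol (1R,5R,7S,9R,10S)-7-[(tert-butyldimethylsilyl)oxy]-9-hydroxy-1,5-dimethyl-8-methylidene-11-oxabicyclo[8.1.0]undecan-4-one F1 is esterified with inversion by a Mitsunobu reaction with acid 24 (PPh3, DIAD, toluene, 0 °C) to give 26. C6 is then set by substrate control plus a stereoinvertive esterification instead of by the catalyst, and both epimers converge on 26.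

Step 17 (metathesis to a tetrasubstituted alkene next to two branched carbons). The fallback sets out from 22 and comes back at 27, and introduces C13 after the ring is closed. Alcohol 22 is acylated with acryloyl chloride 2 (iPr2NEt, CH2Cl2, −20 °C) to (1S,2S,4S,6R,10R)-4-[(tert-butyldimethylsilyl)oxy]-6,10-dimethyl-3-methylidene-7-oxo-11-oxabicyclo[8.1.0]undecan-2-yl prop-2-enoate F2. Ring-closing metathesis (Grubbs II, CH2Cl2, 40 °C) now forms only a trisubstituted alkene and gives (4R,5S,6S,8S,10R)-8-[(tert-butyldimethylsilyl)oxy]-4,5-epoxy-1-oxo-13-norgermacr-7(11)-en-6,12-olide F3. Bromine (CH2Cl2, −78 °C) adds to give (4R,5S,6R,8S,10R)-7,11-dibromo-8-[(tert-butyldimethylsilyl)oxy]-4,5-epoxy-1-oxo-13-norgermacran-6,12-olide F4, and Et3N eliminates HBr to (4R,5S,6S,8S,10R)-11-bromo-8-[(tert-butyldimethylsilyl)oxy]-4,5-epoxy-1-oxo-13-norgermacr-7(11)-en-6,12-olide F5. Stille coupling with (tributylstannyl)methanol (Pd2(dba)3, tri(2-furyl)phosphine, dioxane, 80 °C) gives (4R,5S,6S,8S,10R)-8-[(tert-butyldimethylsilyl)oxy]-4,5-epoxy-13-hydroxy-1-oxogermacr-7(11)-en-6,12-olide F6, and Ac2O/pyridine returns to 27.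

Step 2 (α-iodination of a polymerisation-prone open-chain vinyl ketone). The fallback sets out from 4 and comes back at 7, and brings the halogen in by addition–elimination and a late halide exchange. Bromine (CH2Cl2, −78 °C) adds to 4 to give methyl (2R)-5,6-dibromo-2-methyl-4-oxohexanoate F7, which loses HBr with Et3N to methyl (R)-5-bromo-2-methyl-4-oxohex-5-enoate F8. CBS reduction as in step 3 gives methyl (2R,4S)-5-bromo-4-hydroxy-2-methylhex-5-enoate F9, and silylation as in step 4 gives methyl (2R,4S)-5-bromo-4-[(tert-butyldimethylsilyl)oxy]-2-methylhex-5-enoate F10. Copper-catalysed halide exchange (CuI 10 mol %, NaI, trans-N,N′-dimethylcyclohexane-1,2-diamine, dioxane, 110 °C) converts the alkenyl bromide into iodide 7.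

**Further compounds**
F1 | step 13 | (1R,5R,7S,9R,10S)-7-[(tert-butyldimethylsilyl)oxy]-9-hydroxy-1,5-dimethyl-8-methylidene-11-oxabicyclo[8.1.0]undecan-4-one | CC(C)(C)[Si](C)(C)O[C@H]1C[C@@H](C)C(=O)CC[C@@]2(C)O[C@H]2[C@H](O)C1=C
F2 | step 17 | (1S,2S,4S,6R,10R)-4-[(tert-butyldimethylsilyl)oxy]-6,10-dimethyl-3-methylidene-7-oxo-11-oxabicyclo[8.1.0]undecan-2-yl prop-2-enoate | CC(C)(C)[Si](C)(C)O[C@H]1C[C@@H](C)C(=O)CC[C@@]2(C)O[C@H]2[C@@H](OC(=O)C=C)C1=C
F3 | step 17 | (4R,5S,6S,8S,10R)-8-[(tert-butyldimethylsilyl)oxy]-4,5-epoxy-1-oxo-13-norgermacr-7(11)-en-6,12-olide | CC(C)(C)[Si](C)(C)O[C@H]1C[C@@H](C)C(=O)CC[C@@]2(C)O[C@H]2[C@H]2OC(=O)C=C12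
F4 | step 17 | (4R,5S,6R,8S,10R)-7,11-dibromo-8-[(tert-butyldimethylsilyl)oxy]-4,5-epoxy-1-oxo-13-norgermacran-6,12-olide (C7 and C11 unassigned) | CC(C)(C)[Si](C)(C)O[C@H]1C[C@@H](C)C(=O)CC[C@@]2(C)O[C@H]2[C@H]2OC(=O)C(Br)C12Br
F5 | step 17 | (4R,5S,6S,8S,10R)-11-bromo-8-[(tert-butyldimethylsilyl)oxy]-4,5-epoxy-1-oxo-13-norgermacr-7(11)-en-6,12-olide | CC(C)(C)[Si](C)(C)O[C@H]1C[C@@H](C)C(=O)CC[C@@]2(C)O[C@H]2[C@H]2OC(=O)C(Br)=C12
F6 | step 17 | (4R,5S,6S,8S,10R)-8-[(tert-butyldimethylsilyl)oxy]-4,5-epoxy-13-hydroxy-1-oxogermacr-7(11)-en-6,12-olide | CC(C)(C)[Si](C)(C)O[C@H]1C[C@@H](C)C(=O)CC[C@@]2(C)O[C@H]2[C@H]2OC(=O)C(CO)=C12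
F7 | step 2 | methyl (2R)-5,6-dibromo-2-methyl-4-oxohexanoate (C5 unassigned) | COC(=O)[C@H](C)CC(=O)C(Br)CBr
F8 | step 2 | methyl (R)-5-bromo-2-methyl-4-oxohex-5-enoate | COC(=O)[C@H](C)CC(=O)C(Br)=C
F9 | step 2 | methyl (2R,4S)-5-bromo-4-hydroxy-2-methylhex-5-enoate | COC(=O)[C@H](C)C[C@H](O)C(Br)=C
F10 | step 2 | methyl (2R,4S)-5-bromo-4-[(tert-butyldimethylsilyl)oxy]-2-methylhex-5-enoate | COC(=O)[C@H](C)C[C@H](O[Si](C)(C)C(C)(C)C)C(Br)=C
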